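Start from what is left: after 90.0 min the red run keeps 64.0 % of its substrate, the blue run 55.5 %. Substrate goes to product in a flask charged with free catalyst and reagent.

| setting | red | blue | autumn | dusk |
|---|---|---|---|---|
| substrate | 0.10 M | 0.10 M | 0.10 M | 0.10 M |
| reagent | 0.11 M | 0.16 M | 0.180 M | 0.120 M |
| free catalyst | 0.50 mM | 0.50 mM | 0.50 mM | 0.50 mM |
| remark | run made earlier | run made earlier |  |  |
| time |  |  | 3.0 h | 3.0 h |

| run | time / min | substrate / % | product / % |
|---|---|---|---|
| red | 8.00 | 96.4 | 3.3 |
| red | 25.0 | 88.5 | 11.2 |
| red | 40.0 | 81.9 | 17.6 |
| red | 60.0 | 75.0 | 25.1 |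
| red | 90.0 | 64.0 | 35.1 |
| blue | 20.0 | 88.5 | 10.3 |
| blue | 40.0 | 77.3 | 21.5 |
| blue | 50.0 | 72.3 | 26.4 |
| blue | 80.0 | 60.6 | 40.3 |
| blue | 90.0 | 55.5 | 44.9 |

(readings scatter by 0.5 percentage points)
- the analysis behind the earlier runs scatters by 0.5 percentage points, standard deviation
1. part of the substrate that has reacted at the end, autumn
2. part of the substrate that has reacted at the end, dusk
3. what raising the concentration of reagent from its lowest to its highest value here does to the part of the substrate that has reacted (changes below 5 percentage points count as none) (it rises / no change / it falls)

Take the fractional rate: the rate per fraction of substrate left, a pseudo-first-order constant of the moment. Read it from the last readings: 0.00496 /min red, 0.00654 /min blue. It stays level along each run, as far as the readings show. Comparing the two runs, the fractional rate reads as following the reagent charge to the power n = 0.740.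

Assume one reagent spent per substrate reacted. Reagent then falls to the fraction b = 0.673 in red, 0.722 in blue. That slows the rate by b^n. Yet the fractional rate reads level, so take substrate to slow the rate by less than its fraction s. Write that factor s^a; the two runs give a = 0.484.

Reckon autumn. The start fractional rate is 0.00714 /min. A first pass at that rate gives:

s = 0.277, b = 0.598
substrate factor 0.537, reagent factor 0.684

The drift factor D, the fractional rate at the end over that at the start, s^a b^n / s, is 1.33. Averaging start and end:

s = 0.224, reacted 77.6 %

Dusk, the same way:

start 0.00529 /min, s = 0.386, b = 0.488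
D = 0.962, reacted 60.7 %

The forecast says 71.5 % for autumn and 61 % for dusk; on raising the reagent: it rises. Its ground: “Both runs look first order in substrate”. My autumn figure is higher.

The flask gives 78.1 % for autumn, 61.7 % for dusk, and it rises, by 16 percentage points.

    substrate + free catalyst ⇌ catalyst intermediate A (K = 29.0 /M, k = 6.80 /M/s)
    reagent + catalyst intermediate A → catalyst intermediate B (k = 0.320 /M/s)
    catalyst intermediate B → by-product + catalyst intermediate C (k = 0.0480 /s)
    catalyst intermediate C → free catalyst + product (k = 0.370 /s)
    reagent + by-product ⇌ idle adduct, settled at all times (K = 2.70 /M)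

In dusk at 3.00 h, the half-life of substrate by the forward binding to free catalyst alone is 0.14 h, short against 3.0 h; catalyst intermediate A then holds 42.6 % of the catalyst. With the end states, D reads 1.28 for autumn against my 1.33, and 0.872 for dusk against my 0.962.

Now read dusk at 80 min. There s = 0.655 and b = 0.713, so D = 0.968, and the reckoning gives 34.1 % reacted. The flask gives 34.2 %.

The readings are calculated with made-up constants; the scatter is artificial.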